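The data were generated by integration on assumed constants; the scatter is artificial.

Divide the monomer that chains end up holding by the number of chains begun: that quotient is the asked average, so the flask needs two estimates.

| setting | alder | elm | flask |
|---|---|---|---|
| free monomer | 0.050 M | 0.050 M | 0.050 M |
| initiator | 0.25 mol% | 1 mol% | 0.5 mol% |
| impurity | 0.35 mM | 0.35 mM | 0.35 mM |
| remark | run made earlier | run made earlier |  |
| time |  |  | 6.0 d |

| run | time / d | monomer in chains / % | free monomer / % |
|---|---|---|---|
| alder | 0.417 | 63 | 37 |
| alder | 1.25 | 80 | 14 |
| alder | 2.00 | 88 | 7 |
| alder | 3.00 | 91 | 6 |
| alder | 5.00 | 91 | 1 |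
| alder | 6.00 | 94 | 3 |
| elm | 0.417 | 94 | 3 |
| elm | 1.25 | 99 | 0 |
| elm | 2.00 | 100 | 1 |
| elm | 3.00 | 97 | 2 |
| elm | 5.00 | 96 | 0 |
| elm | 6.00 | 99 | 0 |

(readings scatter by 1.5 percentage points)

- the average divides the monomer in chains by the number of chains begun, living and dead together
- the earlier runs do not show the number of chains; that part of a forecast is a guess

- average number of monomer units in a chain (chains begun, living or dead) at 6.0 d
- part of the free monomer that has reacted at 6.0 d

The numerator is the monomer budget, the concentration of monomer in chains late in a run. Late elm readings of 97%, 96% and 99% put this monomer budget near 48.7 mM. One chain per initiator charged to the flask, 0.250 mM, then gives an average of 195.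

The objection is the impurity. Alder charged 0.125 mM of initiator against 0.35 mM of impurity, so one-for-one removal ahead of all else leaves alder no chains, yet alder's readings show monomer in chains. The rate has to count the ends instead.

While the number of ends holds steady, free monomer falls as exp(−κt), with κ a pseudo-first-order constant proportional to the ends. The first readings, each with its scatter, give κ of 2.38 /d for alder and 8.41 /d for elm. The flask's loading lies midway between them on a logarithmic scale, so its κ is about 4.48 /d. Taking elm's chains as its initiator beyond impurity, 0.150 mM, and scaling them by κ, this reckoning gives the flask 0.0799 mM of chains and an average near 609. That assumption is a guess, since the earlier runs do not show the number of chains.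

A constant κ has its own objection: alder's κt at the end is 14.3, while its reading gives ln(charge/left) of only 3.51. Scaling that integral by the rates gives the flask 6.59, so this reckoning puts about 99.9% as reacted.

The forecast, lower on the average than this reckoning, gave 185 (100 to 250) and 99% (97% to 99.9%), adding “Impurity-started chains would lower it”.

The flask gives an average of 1040 with 99.7% reacted.

    free monomer + initiator → living end + monomer in chains (k = 78.0 /M/h)
    free monomer + living end → monomer in chains + living end, rate k2*[living end]*[free monomer] (k = 7100 /M/h)
    initiator + impurity → spent initiator A (k = 72000 /M/h)
    free monomer → uncatalysed product (k = 0.00390 /h)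
    2 living end → dead end B (k = 2400 /M/h)

At 6.00 d the flask holds 2.03 × 10⁻⁴ M of spent initiator A, from 0.250 mM of initiator charged. The monomer budget divided by the flask's average gives 0.0468 mM of chains begun, against the 0.0799 mM reckoned. A neighbour flask, the same but charged with 2.1 × 10⁻⁴ M of impurity, reaches an average of 593, so the same budget gives it 0.0821 mM of chains begun.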